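(The readings are calculated for an exercise; scatter was added.)

A solution with a single equilibrium constant cannot leave nearly the same substrate behind at every charge, yet the three runs below came close to doing so.

| setting | alpha | eta | zeta | Saturday's | Sunday's | Thursday's | Monday's |
|---|---|---|---|---|---|---|---|
| substrate | 5.9 mM | 15 mM | 41 mM | 6.0 mM | 20 mM | 40 mM | 12 mM |
| remark | run made earlier | run made earlier | run made earlier |  |  |  |  |
| time |  |  |  | 2.5 d | 2.5 d | 2.5 d | 2.5 d |

| run | time / h | product / % |
|---|---|---|
| alpha | 8.00 | 20.8 |
| alpha | 15.0 | 31.9 |
| alpha | 25.0 | 38.7 |
| alpha | 30.0 | 42.3 |
| alpha | 40.0 | 46.4 |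
| eta | 4.00 | 30.4 |
| eta | 10.0 | 49.6 |
| eta | 20.0 | 63.8 |
| eta | 30.0 | 72.5 |
| eta | 40.0 | 72.8 |
| zeta | 4.00 | 53.4 |
| zeta | 10.0 | 74.2 |
| zeta | 20.0 | 82.8 |
| zeta | 30.0 | 87.0 |
| zeta | 40.0 | 92.0 |

(standard deviation of a reading: 1 percentage point)

- percent here means substrate units held: one product or crystals counts as two
- what is said of product includes crystals
- crystals is a solid; its amount is given per volume of the solution
- the numbers in the tables scatter with a standard deviation of 1 percentage point
- on the list of suspects stand: 2 substrate <-> product; crystals <-> product

- the flasks put in order of amount of product, in percent of the substrate charged, best first, at 2.5 d (Saturday's / Sunday's / Thursday's / Monday's)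
- the amount of product, in percent of the substrate charged of the flask you put first, at 2.5 d
- the amount of product, in percent of the substrate charged of the flask you put last, at 2.5 d

I read the last row of each table. One product counts as two substrate, so whatever is not product is substrate, and the substrate left is the charge times the missing percentage. After 40.0 h alpha had left 3.16 mM, eta 4.08 mM and zeta 3.28 mM, though zeta's charge was 6.95 times alpha's. Product over substrate squared meanwhile climbed from 0.137 /mM in alpha to 1.75 /mM in zeta, so I took crystals to be holding the solution.

I then computed only the small remainder. I kept the mean of the three rows as the substrate floor, my reading of the free substrate left beside crystals after 40.0 h, 3.51 mM. It is a reading of scattered rows and not an end value, since zeta was still rising from 87.0% to 92.0%, so the substrate in a longer flask may lie lower. Product in percent is one minus floor over charge: 91.2% for Thursday's, 82.5% for Sunday's, 70.8% for Monday's. The spread of the rows, 0.920 mM, costs Thursday's 2.29% of its charge but Saturday's 15.3%. For Saturday's I therefore used alpha's own remainder, which gave 47.3%, with alpha still rising from 42.3% to 46.4% at its end.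

The forecast, above me on the last flask, said Thursday's > Sunday's > Monday's > Saturday's, with 91% and 50%, holding that “Crystals must therefore pin the free substrate”.

The flasks gave Thursday's > Sunday's > Monday's > Saturday's, with 91.8% first, then 84.0%, 73.9% and 50.4%.

    2 substrate ⇌ product (K = 74.7 /M, k = 9.98 × 10⁻⁴ /M/s)
    crystals ⇌ product, rate k2*(cs2 - [product]) while solid is left; crystals form when [product] > cs2 (solubility = 0.580 mM, k = 0.00154 /s)

In Thursday's flask the step between substrate and dissolved product relaxed by itself with a half-life of 0.304 d at 2.50 d, shorter than the 2.5 d of the flask, and net, dissolved product was made at 0.992 of the rate at which it was used up. That is close to thermodynamic control, and Thursday's held 3.27 mM of substrate at 2.50 d, below my reading of 3.51 mM. For a neighbour of Thursday's charged with 68 mM, the floor gives 94.8%, and that flask stood at 95.1% product, with 4.9% of its charge left as substrate.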